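## Retrosynthetic overview

1. The two acetates and the lactone C3 oxygen go on last (enolate hydroxylation anti to the C4 substituent, then acetylation). The lactone itself comes from a 1,4-diol made by reducing a menthyloxy-butanolide.
2. The bond from the quaternary ring carbon C1 of the hydroazulene to the side chain is made by decarboxylative tertiary-radical conjugate addition of a hydroazulene N-acyloxyphthalimide (fragment 1) to a (5S)-menthyloxybutenolide carrying the acetate arm (fragment 2).
3. The cis ring fusion (C3a, C8a) comes from hydroxyl-directed hydrogenation of a C3a=C8a bicyclic allylic alcohol. Its C8 carbinol (CBS reduction) is a temporary stereocentre that later becomes the exocyclic methylene carbon.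
4. The cyclopentane is annulated onto a seven-membered vinylogous ester by making C1–C2 and C3–C3a in one operation (enolate addition to vinyltriphenylphosphonium, then intramolecular Wittig). Enabling feature: the ester α-carbon (future C1) and the ring carbonyl carbon (future C3a, next to the gem-dimethyl carbon C4) are 1,3-related through C8a. C8a is the α-carbon of the vinylogous ester and has no acidic hydrogen, and the second ring carbonyl (C8) is masked as the enol ether.
5. Ring order: seven-membered carbocycle (bought as cycloheptane-1,3-dione), cyclopentane (step 5), lactone (step 17).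

Key step: step 5

Remark: step 5 forms C1 of the hydroazulene in both configurations. Compounds 11–17 are carried as C1-epimer mixtures (centre left undefined in their SMILES), because C1 becomes a planar radical in step 15 and is set there.

## Route

Step 1
Reactants: 1 cycloheptane-1,3-dione
Product: 2 3-(2-methylpropoxy)cyclohept-2-en-1-one
Conditions: 2-methylpropan-1-ol, PPTS (cat.), toluene, reflux, Dean–Stark
Reagents that add atoms: 2-methylpropan-1-ol, CC(C)CO
Why: Acid-catalysed condensation of the symmetric 1,3-dione with the alcohol under azeotropic water removal should give the single vinylogous ester (vinylogous esterification).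

Step 2
Reactants: 2 3-(2-methylpropoxy)cyclohept-2-en-1-one
Product: 4 7,7-dimethyl-3-(2-methylpropoxy)cyclohept-2-en-1-one, via monomethyl ketone 3 (not isolated)
Conditions: LiN(i-Pr)2, THF, −78 °C, then MeI; again LiN(i-Pr)2, −78 °C, then MeI, −78 °C to rt
Reagents that add atoms: iodomethane, CI
Why: Kinetic deprotonation of a vinylogous ester occurs at the α′ carbon (C7), so two enolate methylations should place the gem-dimethyl group next to the carbonyl (enolate alkylation, no stereocentre).

Step 3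
Reactants: 4 7,7-dimethyl-3-(2-methylpropoxy)cyclohept-2-en-1-one
Product: 5 2-iodo-7,7-dimethyl-3-(2-methylpropoxy)cyclohept-2-en-1-one
Conditions: N-iodosuccinimide, CH2Cl2, 0 °C to rt, dark
Reagents that add atoms: N-iodosuccinimide, O=C1CCC(=O)N1I
Why: Electrophilic iodination at C2, the nucleophilic enol-ether carbon of the vinylogous ester, should give the α-iodo enone.

Step 4
Reactants: 5 2-iodo-7,7-dimethyl-3-(2-methylpropoxy)cyclohept-2-en-1-one; 6 methyl 2-bromopropanoate
Product: 8 methyl 2-[6,6-dimethyl-2-(2-methylpropoxy)-7-oxocyclohept-1-en-1-yl]propanoate (racemic), via Reformatsky reagent 7 (not isolated)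
Conditions: Zn dust, THF, rt (6 to 7); then 5, Pd[P(t-Bu)3]2 (5 mol %), THF, 50 °C
Reagents that add atoms: none
Why: Negishi cross-coupling of the vinyl iodide with a zinc ester enolate (Reformatsky reagent) should attach the propanoate at C2; its stereocentre forms racemic and becomes the quaternary carbon in step 5.

Step 5
Reactants: 8 methyl 2-[6,6-dimethyl-2-(2-methylpropoxy)-7-oxocyclohept-1-en-1-yl]propanoate
Product: 11 methyl 1,4,4-trimethyl-8-oxo-1,2,3,4,5,6,7,8-octahydroazulene-1-carboxylate (racemic), via phosphonium ylide 9 (not isolated), via alkoxy diene 10 (not isolated)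
Conditions: KN(SiMe3)2 (1.0 equiv), THF, −78 °C; CH2=CHPPh3Br, THF/DMF, −78 to 65 °C; then 1 M HCl, THF, rt
Reagents that add atoms: vinyltriphenylphosphonium bromide, C=C[P+](c1ccccc1)(c1ccccc1)c1ccccc1.[Br-]; water, O
Why: KN(SiMe3)2 removes the ester α-hydrogen (the ring α′ position is quaternary and C2 of the vinylogous ester has no hydrogen), and the enolate adds in Michael fashion to the vinylphosphonium salt, forming the C1–C2 bond and the quaternary carbon C1 and leaving a non-stabilised ylide at C3. The ylide carbon then attacks the ring carbonyl carbon (future C3a) in a 5-exo-trig closure and the oxaphosphetane collapses to the C3=C3a alkene and Ph3PO (intramolecular Wittig); dilute acid hydrolyses the resulting 1-alkoxydiene with protonation at C3 to the conjugated C3a=C8a enone. The closest known reaction is the Schweizer cyclopentene annulation of γ-oxo carbanions with vinyltriphenylphosphonium bromide, together with the known Wittig olefination of vinylogous ester carbonyls. The only new stereocentre, C1, is formed without control on purpose, because it is planarised in step 15 and all later stereocentres are set independently of it. The step needs site-selective deprotonation and chemoselective olefination of the ring carbonyl; the substrate secures both, since ylide attack on the ester would need a four-membered ring, the second ring carbonyl is masked as the enol ether, and the single equivalent of base is consumed before the phosphonium salt is added.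

Step 6
Reactants: 11 methyl 1,4,4-trimethyl-8-oxo-1,2,3,4,5,6,7,8-octahydroazulene-1-carboxylate
Product: 12 methyl (8S)-8-hydroxy-1,4,4-trimethyl-1,2,3,4,5,6,7,8-octahydroazulene-1-carboxylate
Conditions: (R)-2-methyl-CBS-oxazaborolidine (20 mol %), BH3·SMe2, THF, −20 °C
Reagents that add atoms: none
Why: Corey–Bakshi–Shibata reduction under catalyst control (tetrasubstituted alkenyl arm as the large group) should set C8 as S in both C1 epimers.

Step 7
Reactants: 12 methyl (8S)-8-hydroxy-1,4,4-trimethyl-1,2,3,4,5,6,7,8-octahydroazulene-1-carboxylate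
Product: 13 methyl (3aR,8S,8aR)-8-hydroxy-1,4,4-trimethyldecahydroazulene-1-carboxylate
Conditions: [Ir(cod)(PCy3)(py)]PF6 (5–10 mol %), H2 (1–5 atm), CH2Cl2, rt
Reagents that add atoms: none
Why: Hydroxyl-directed hydrogenation with the cationic iridium catalyst should deliver both hydrogens to the C3a=C8a face syn to the C8 hydroxyl, giving the cis ring fusion with absolute configuration relayed from C8.

Step 8
Reactants: 13 methyl (3aR,8S,8aR)-8-hydroxy-1,4,4-trimethyldecahydroazulene-1-carboxylate
Product: 14 methyl (3aR,8aR)-1,4,4-trimethyl-8-oxodecahydroazulene-1-carboxylate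
Conditions: Pr4N[RuO4] (5 mol %), N-methylmorpholine N-oxide, 4 Å MS, CH2Cl2, rt
Reagents that add atoms: none
Why: Ley–Griffith oxidation is neutral, so the enolisable ring-fusion centre C8a should be kept while the temporary C8 stereocentre is removed.

Step 9
Reactants: 14 methyl (3aR,8aR)-1,4,4-trimethyl-8-oxodecahydroazulene-1-carboxylate
Product: 15 methyl (3aR,8aS)-1,4,4-trimethyl-8-methylidenedecahydroazulene-1-carboxylate
Conditions: Zn, CH2Br2, TiCl4, THF/CH2Cl2, 0 °C to rt
Reagents that add atoms: dibromomethane, BrCBr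
Why: Takai–Lombardo methylenation is non-basic and ketone-selective, so it should install the exocyclic alkene without epimerising C8a or touching the ester.

Step 10
Reactants: 15 methyl (3aR,8aS)-1,4,4-trimethyl-8-methylidenedecahydroazulene-1-carboxylate
Product: 16 (3aR,8aS)-1,4,4-trimethyl-8-methylidenedecahydroazulene-1-carboxylic acid
Conditions: LiI, pyridine, reflux; then 1 M HCl (work-up)
Reagents that add atoms: none
Why: Iodide cleaves the hindered methyl ester by SN2 attack at the methyl carbon, which avoids attack at the neopentyl-type carbonyl and avoids strong acid that could migrate the exocyclic alkene.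

Step 11
Reactants: 16 (3aR,8aS)-1,4,4-trimethyl-8-methylidenedecahydroazulene-1-carboxylic acid
Product: 17 1,3-dioxoisoindolin-2-yl (3aR,8aS)-1,4,4-trimethyl-8-methylidenedecahydroazulene-1-carboxylate
Conditions: N-hydroxyphthalimide, N,N′-diisopropylcarbodiimide, DMAP (cat.), CH2Cl2, rt
Reagents that add atoms: N-hydroxyphthalimide, O=C1c2ccccc2C(=O)N1O
Why: Carbodiimide (Steglich-type) esterification should give the redox-active N-acyloxyphthalimide of the tertiary acid.

Step 12
Reactants: 18 5-hydroxyfuran-2(5H)-one; 19 (+)-menthol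
Product: 20 (5S)-5-{[(1S,2R,5S)-5-methyl-2-(propan-2-yl)cyclohexyl]oxy}furan-2(5H)-one
Conditions: camphorsulfonic acid (cat.), toluene, reflux, Dean–Stark; crystallisation from petroleum ether
Reagents that add atoms: none
Why: Acid-catalysed acetalisation gives both C5 epimers, which equilibrate under acid while the (5S) epimer of the (+)-menthyl series (mirror image of the well-known crystalline l-menthyl compound) crystallises, so C5 is set by the auxiliary.

Step 13
Reactants: 20 (5S)-5-{[(1S,2R,5S)-5-methyl-2-(propan-2-yl)cyclohexyl]oxy}furan-2(5H)-one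
Product: 22 (5S)-3-bromo-5-{[(1S,2R,5S)-5-methyl-2-(propan-2-yl)cyclohexyl]oxy}furan-2(5H)-one, via dibromolactone 21 (not isolated)
Conditions: Br2, CH2Cl2, 0 °C; then Et3N, 0 °C to rt
Reagents that add atoms: bromine, BrBr
Why: Bromine addition to the butenolide alkene and E2 loss of HBr through the acidic α-hydrogen should give the α-bromobutenolide with C5 untouched.

Step 14
Reactants: 22 (5S)-3-bromo-5-{[(1S,2R,5S)-5-methyl-2-(propan-2-yl)cyclohexyl]oxy}furan-2(5H)-one; 23 tert-butyl bromoacetate
Product: 25 tert-butyl 2-[(5S)-5-{[(1S,2R,5S)-5-methyl-2-(propan-2-yl)cyclohexyl]oxy}-2-oxo-2,5-dihydrofuran-3-yl]acetate, via Reformatsky reagent 24 (not isolated)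
Conditions: Zn dust, THF, rt (23 to 24); then 22, Pd[P(t-Bu)3]2 (5 mol %), THF, rt
Reagents that add atoms: none
Why: Negishi coupling of the vinyl bromide with the Reformatsky reagent runs under neutral conditions, which should avoid base-induced migration of the butenolide double bond.

Step 15
Reactants: 17 1,3-dioxoisoindolin-2-yl (3aR,8aS)-1,4,4-trimethyl-8-methylidenedecahydroazulene-1-carboxylate; 25 tert-butyl 2-[(5S)-5-{[(1S,2R,5S)-5-methyl-2-(propan-2-yl)cyclohexyl]oxy}-2-oxo-2,5-dihydrofuran-3-yl]acetate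
Product: 26 tert-butyl 2-[(3R,4R,5S)-5-{[(1S,2R,5S)-5-methyl-2-(propan-2-yl)cyclohexyl]oxy}-2-oxo-4-[(1R,3aR,8aS)-1,4,4-trimethyl-8-methylidenedecahydroazulen-1-yl]oxolan-3-yl]acetate
Conditions: Ru(bpy)3(PF6)2 (1 mol %), Hantzsch ester (1.5 equiv), i-Pr2NEt·HBF4, CH2Cl2, blue LEDs, rt
Reagents that add atoms: none
Why: Photoredox decarboxylative Giese reaction: the tertiary C1 radical should add to the butenolide β-carbon from the convex face of the cis-hydroazulene (anti to the seven-membered ring, setting C1) and anti to the menthyloxy group (setting the β-carbon), and the α-acyl radical then takes hydrogen anti to the new quaternary substituent, placing the acetate arm cis to it.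

Step 16
Reactants: 26 tert-butyl 2-[(3R,4R,5S)-5-{[(1S,2R,5S)-5-methyl-2-(propan-2-yl)cyclohexyl]oxy}-2-oxo-4-[(1R,3aR,8aS)-1,4,4-trimethyl-8-methylidenedecahydroazulen-1-yl]oxolan-3-yl]acetate
Product: 28 tert-butyl (3R,4R)-5-hydroxy-3-(hydroxymethyl)-4-[(1R,3aR,8aS)-1,4,4-trimethyl-8-methylidenedecahydroazulen-1-yl]pentanoate, via lactol 27 (not isolated)
Conditions: i-Bu2AlH (1.2 equiv), CH2Cl2, −78 °C; then MeOH, NaBH4, 0 °C
Reagents that add atoms: none
Why: i-Bu2AlH should reduce the activated acyl-acetal lactone to the lactol faster than it attacks the tert-butyl ester, and NaBH4 then reduces the ring-opened dialdehyde (menthol is lost) to the 1,4-diol without touching the ester or the stereocentres.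

Step 17
Reactants: 28 tert-butyl (3R,4R)-5-hydroxy-3-(hydroxymethyl)-4-[(1R,3aR,8aS)-1,4,4-trimethyl-8-methylidenedecahydroazulen-1-yl]pentanoate
Product: 29 (4R)-4-{(1R)-2-hydroxy-1-[(1R,3aR,8aS)-1,4,4-trimethyl-8-methylidenedecahydroazulen-1-yl]ethyl}oxolan-2-one
Conditions: camphorsulfonic acid (cat.), toluene, 60 °C
Reagents that add atoms: none
Why: Acid-catalysed intramolecular transesterification should close the five-membered lactone (5-exo-trig) from the hydroxymethyl group, which is favoured kinetically and thermodynamically over the six-membered lactone from the other primary alcohol.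

Step 18
Reactants: 29 (4R)-4-{(1R)-2-hydroxy-1-[(1R,3aR,8aS)-1,4,4-trimethyl-8-methylidenedecahydroazulen-1-yl]ethyl}oxolan-2-one
Product: 30 (3S,4R)-3-hydroxy-4-{(1R)-2-hydroxy-1-[(1R,3aR,8aS)-1,4,4-trimethyl-8-methylidenedecahydroazulen-1-yl]ethyl}oxolan-2-one
Conditions: KN(SiMe3)2 (2.3 equiv), THF, −78 °C; then 3-phenyl-2-(phenylsulfonyl)oxaziridine, −78 °C; NH4Cl (aq)
Reagents that add atoms: 3-phenyl-2-(phenylsulfonyl)oxaziridine, O=S(=O)(N1OC1c1ccccc1)c1ccccc1
Why: Davis hydroxylation of the lactone enolate (formed beside the potassium alkoxide) should occur on the face anti to the bulky C4 substituent and give the trans (3S) hydroxy lactone.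

Step 19
Reactants: 30 (3S,4R)-3-hydroxy-4-{(1R)-2-hydroxy-1-[(1R,3aR,8aS)-1,4,4-trimethyl-8-methylidenedecahydroazulen-1-yl]ethyl}oxolan-2-one
Product: 31 (3S,4R)-4-{(1R)-2-acetoxy-1-[(1R,3aR,8aS)-1,4,4-trimethyl-8-methylidenedecahydroazulen-1-yl]ethyl}-2-oxooxolan-3-yl acetate
Conditions: Ac2O, pyridine, DMAP (cat.), CH2Cl2, 0 °C to rt
Reagents that add atoms: acetic anhydride, CC(=O)OC(C)=O
Why: DMAP-catalysed acetylation of the primary and the secondary alcohol should give the target without touching any stereocentre.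

## Compound list

1 | cycloheptane-1,3-dione | O=C1CC(=O)CCCC1 | starting material
2 | 3-(2-methylpropoxy)cyclohept-2-en-1-one | CC(C)COC1=CC(=O)CCCC1 | intermediate
3 | 7-methyl-3-(2-methylpropoxy)cyclohept-2-en-1-one (racemic, not isolated) | CC(C)COC1=CC(=O)C(C)CCC1 | intermediate
4 | 7,7-dimethyl-3-(2-methylpropoxy)cyclohept-2-en-1-one | CC(C)COC1=CC(=O)C(C)(C)CCC1 | intermediate
5 | 2-iodo-7,7-dimethyl-3-(2-methylpropoxy)cyclohept-2-en-1-one | CC(C)COC1=C(I)C(=O)C(C)(C)CCC1 | intermediate
6 | methyl 2-bromopropanoate (racemic) | COC(=O)C(C)Br | starting material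
7 | (1-methoxy-1-oxopropan-2-yl)zinc bromide (not isolated) | COC(=O)C(C)[Zn]Br | intermediate
8 | methyl 2-[6,6-dimethyl-2-(2-methylpropoxy)-7-oxocyclohept-1-en-1-yl]propanoate (racemic) | COC(=O)C(C)C1=C(OCC(C)C)CCCC(C)(C)C1=O | intermediate
9 | methyl 2-[6,6-dimethyl-2-(2-methylpropoxy)-7-oxocyclohept-1-en-1-yl]-2-methyl-4-(triphenyl-λ5-phosphanylidene)butanoate (not isolated) | COC(=O)C(C)(CC=P(c1ccccc1)(c1ccccc1)c1ccccc1)C1=C(OCC(C)C)CCCC(C)(C)C1=O | intermediate
10 | methyl 1,4,4-trimethyl-8-(2-methylpropoxy)-1,2,4,5,6,7-hexahydroazulene-1-carboxylate (C3=C3a, C8=C8a diene, not isolated) | COC(=O)C1(C)CC=C2C1=C(OCC(C)C)CCCC2(C)C | intermediate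
11 | methyl 1,4,4-trimethyl-8-oxo-1,2,3,4,5,6,7,8-octahydroazulene-1-carboxylate (C3a=C8a enone, racemic) | COC(=O)C1(C)CCC2=C1C(=O)CCCC2(C)C | intermediate
12 | methyl (8S)-8-hydroxy-1,4,4-trimethyl-1,2,3,4,5,6,7,8-octahydroazulene-1-carboxylate (both C1 epimers) | O[C@H]1CCCC(C)(C)C2=C1C(C)(C(=O)OC)CC2 | intermediate
13 | methyl (3aR,8S,8aR)-8-hydroxy-1,4,4-trimethyldecahydroazulene-1-carboxylate (cis-fused, OH cis to both ring-fusion H; both C1 epimers) | O[C@H]1CCCC(C)(C)[C@@H]2CCC(C)(C(=O)OC)[C@H]12 | intermediate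
14 | methyl (3aR,8aR)-1,4,4-trimethyl-8-oxodecahydroazulene-1-carboxylate (cis-fused; both C1 epimers) | O=C1CCCC(C)(C)[C@@H]2CCC(C)(C(=O)OC)[C@H]12 | intermediate
15 | methyl (3aR,8aS)-1,4,4-trimethyl-8-methylidenedecahydroazulene-1-carboxylate (both C1 epimers) | C=C1CCCC(C)(C)[C@@H]2CCC(C)(C(=O)OC)[C@H]12 | intermediate
16 | (3aR,8aS)-1,4,4-trimethyl-8-methylidenedecahydroazulene-1-carboxylic acid (both C1 epimers) | C=C1CCCC(C)(C)[C@@H]2CCC(C)(C(=O)O)[C@H]12 | intermediate
17 | 1,3-dioxoisoindolin-2-yl (3aR,8aS)-1,4,4-trimethyl-8-methylidenedecahydroazulene-1-carboxylate (both C1 epimers) | C=C1CCCC(C)(C)[C@@H]2CCC(C)(C(=O)ON3C(=O)c4ccccc4C3=O)[C@H]12 | intermediate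
18 | 5-hydroxyfuran-2(5H)-one (racemic) | OC1OC(=O)C=C1 | starting material
19 | (+)-menthol, (1S,2R,5S)-5-methyl-2-(propan-2-yl)cyclohexan-1-ol | CC(C)[C@H]1CC[C@H](C)C[C@@H]1O | starting material
20 | (5S)-5-{[(1S,2R,5S)-5-methyl-2-(propan-2-yl)cyclohexyl]oxy}furan-2(5H)-one | O=C1C=C[C@@H](O[C@H]2C[C@@H](C)CC[C@@H]2C(C)C)O1 | intermediate
21 | (5S)-3,4-dibromo-5-{[(1S,2R,5S)-5-methyl-2-(propan-2-yl)cyclohexyl]oxy}oxolan-2-one (not isolated) | O=C1C(Br)C(Br)[C@@H](O[C@H]2C[C@@H](C)CC[C@@H]2C(C)C)O1 | intermediate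
22 | (5S)-3-bromo-5-{[(1S,2R,5S)-5-methyl-2-(propan-2-yl)cyclohexyl]oxy}furan-2(5H)-one | O=C1C(Br)=C[C@@H](O[C@H]2C[C@@H](C)CC[C@@H]2C(C)C)O1 | intermediate
23 | tert-butyl bromoacetate | CC(C)(C)OC(=O)CBr | starting material
24 | (2-tert-butoxy-2-oxoethyl)zinc bromide (not isolated) | CC(C)(C)OC(=O)C[Zn]Br | intermediate
25 | tert-butyl 2-[(5S)-5-{[(1S,2R,5S)-5-methyl-2-(propan-2-yl)cyclohexyl]oxy}-2-oxo-2,5-dihydrofuran-3-yl]acetate | CC(C)(C)OC(=O)CC1=C[C@@H](O[C@H]2C[C@@H](C)CC[C@@H]2C(C)C)OC1=O | intermediate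
26 | tert-butyl 2-[(3R,4R,5S)-5-{[(1S,2R,5S)-5-methyl-2-(propan-2-yl)cyclohexyl]oxy}-2-oxo-4-[(1R,3aR,8aS)-1,4,4-trimethyl-8-methylidenedecahydroazulen-1-yl]oxolan-3-yl]acetate | C=C1CCCC(C)(C)[C@@H]2CC[C@@](C)([C@@H]3[C@@H](O[C@H]4C[C@@H](C)CC[C@@H]4C(C)C)OC(=O)[C@@H]3CC(=O)OC(C)(C)C)[C@H]12 | intermediate
27 | lactol of 26: tert-butyl 2-[(3R,4R,5S)-2-hydroxy-5-(menthyloxy)-4-(hydroazulenyl)oxolan-3-yl]acetate (anomer mixture, not isolated) | C=C1CCCC(C)(C)[C@@H]2CC[C@@](C)([C@@H]3[C@@H](O[C@H]4C[C@@H](C)CC[C@@H]4C(C)C)OC(O)[C@@H]3CC(=O)OC(C)(C)C)[C@H]12 | intermediate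
28 | tert-butyl (3R,4R)-5-hydroxy-3-(hydroxymethyl)-4-[(1R,3aR,8aS)-1,4,4-trimethyl-8-methylidenedecahydroazulen-1-yl]pentanoate | C=C1CCCC(C)(C)[C@@H]2CC[C@@](C)([C@H](CO)[C@H](CO)CC(=O)OC(C)(C)C)[C@H]12 | intermediate
29 | (4R)-4-{(1R)-2-hydroxy-1-[(1R,3aR,8aS)-1,4,4-trimethyl-8-methylidenedecahydroazulen-1-yl]ethyl}oxolan-2-one | C=C1CCCC(C)(C)[C@@H]2CC[C@@](C)([C@H](CO)[C@@H]3COC(=O)C3)[C@H]12 | intermediate
30 | (3S,4R)-3-hydroxy-4-{(1R)-2-hydroxy-1-[(1R,3aR,8aS)-1,4,4-trimethyl-8-methylidenedecahydroazulen-1-yl]ethyl}oxolan-2-one | C=C1CCCC(C)(C)[C@@H]2CC[C@@](C)([C@H](CO)[C@@H]3COC(=O)[C@H]3O)[C@H]12 | intermediate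
31 | (3S,4R)-4-{(1R)-2-acetoxy-1-[(1R,3aR,8aS)-1,4,4-trimethyl-8-methylidenedecahydroazulen-1-yl]ethyl}-2-oxooxolan-3-yl acetate | C=C1CCCC(C)(C)[C@@H]2CC[C@@](C)([C@H](COC(C)=O)[C@@H]3COC(=O)[C@H]3OC(C)=O)[C@H]12 | target

## Step count and risks

Total: 19 steps. Longest linear sequence: 16 steps (steps 1–11, then 15–19); fragment 2 takes steps 12–14.

Steps most likely to fail:

**Step 5 (key annulation).** The non-stabilised ylide may be quenched by proton transfer or add too slowly to the hindered, weakly electrophilic ring carbonyl, and γ-deprotonation of the vinylogous ester may compete with ester enolisation. The fallback sets out from 8 and comes back at 11, making the two bonds one after the other. The potassium enolate of 8 is alkylated with 1-bromo-2-chloroethane to methyl 4-chloro-2-[6,6-dimethyl-2-(2-methylpropoxy)-7-oxocyclohept-1-en-1-yl]-2-methylbutanoate F1. Halide exchange (NaI, acetone) gives the corresponding iodide, methyl 2-[6,6-dimethyl-2-(2-methylpropoxy)-7-oxocyclohept-1-en-1-yl]-4-iodo-2-methylbutanoate F2. A samarium Barbier cyclisation (SmI2, HMPA, THF) closes the five-membered ring onto the ring carbonyl to the tertiary carbinol methyl 3a-hydroxy-1,4,4-trimethyl-8-(2-methylpropoxy)-1,2,3,3a,4,5,6,7-octahydroazulene-1-carboxylate F3. Dilute HCl then hydrolyses and dehydrates F3 to 11 (Stork–Danheiser transposition).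

**Step 7 (directed hydrogenation).** Hydrogen uptake at the tetrasubstituted alkene flanked by two quaternary carbons may be too slow, or hydrogen may be delivered from the wrong face through coordination of the ester. The fallback sets out from 11 and comes back at 13, replacing hydrogenation by a sigmatropic hydrogen transfer and a hydroboration. Reduction of 11 with the enantiomeric (S)-oxazaborolidine gives methyl (8R)-8-hydroxy-1,4,4-trimethyl-1,2,3,4,5,6,7,8-octahydroazulene-1-carboxylate F4. Mitsunobu displacement with 2-nitrobenzenesulfonylhydrazide (PPh3, DIAD, THF, −30 °C) gives with inversion the allylic sulfonylhydrazine methyl (8S)-8-[1-(2-nitrobenzenesulfonyl)hydrazinyl]-1,4,4-trimethyl-1,2,3,4,5,6,7,8-octahydroazulene-1-carboxylate F5. On warming F5 loses the sulfinic acid to the monoalkyl diazene methyl (8S)-8-diazenyl-1,4,4-trimethyl-1,2,3,4,5,6,7,8-octahydroazulene-1-carboxylate F6. Retro-ene loss of dinitrogen from F6 delivers hydrogen to C3a on the face that carried nitrogen and moves the alkene, giving methyl (3aS)-1,4,4-trimethyl-1,2,3,3a,4,5,6,7-octahydroazulene-1-carboxylate F7 (C8=C8a alkene). Hydroboration–oxidation of F7 (BH3·THF, then NaOH, H2O2) from the face of the C3a hydrogen, anti to the gem-dimethyl carbon, should give 13.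

**Step 15 (radical fragment union).** Addition of the tertiary radical to the trisubstituted acceptor may be slow, the acceptor double bond may migrate out of the ring, or face selectivity in the final hydrogen transfer may erode. The fallback sets out from 17 and 20 and comes back at 26, adding the acetate arm after the coupling. Under the same photoredox conditions 17 is coupled with the unsubstituted butenolide 20 to (4R,5S)-5-{[(1S,2R,5S)-5-methyl-2-(propan-2-yl)cyclohexyl]oxy}-4-[(1R,3aR,8aS)-1,4,4-trimethyl-8-methylidenedecahydroazulen-1-yl]oxolan-2-one F8. Aldol addition of its lithium enolate (LiN(SiMe3)2, THF, −78 °C) to tert-butyl glyoxylate gives the carbinol tert-butyl 2-hydroxy-2-[(4R,5S)-5-(menthyloxy)-2-oxo-4-(hydroazulenyl)oxolan-3-yl]acetate F9. Dehydration (MsCl, Et3N, then DBU) gives the alkylidene lactone tert-butyl 2-[(4S,5S)-5-(menthyloxy)-2-oxo-4-(hydroazulenyl)oxolan-3-ylidene]acetate F10. Conjugate reduction of F10 with [(Ph3P)CuH]6 places hydrogen at the lactone α-carbon anti to the C4 substituent and should give 26.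

Further compounds
F1 | step 5 | methyl 4-chloro-2-[6,6-dimethyl-2-(2-methylpropoxy)-7-oxocyclohept-1-en-1-yl]-2-methylbutanoate | COC(=O)C(C)(CCCl)C1=C(OCC(C)C)CCCC(C)(C)C1=O
F2 | step 5 | methyl 2-[6,6-dimethyl-2-(2-methylpropoxy)-7-oxocyclohept-1-en-1-yl]-4-iodo-2-methylbutanoate | COC(=O)C(C)(CCI)C1=C(OCC(C)C)CCCC(C)(C)C1=O
F3 | step 5 | methyl 3a-hydroxy-1,4,4-trimethyl-8-(2-methylpropoxy)-1,2,3,3a,4,5,6,7-octahydroazulene-1-carboxylate | COC(=O)C1(C)CCC2(O)C1=C(OCC(C)C)CCCC2(C)C
F4 | step 7 | methyl (8R)-8-hydroxy-1,4,4-trimethyl-1,2,3,4,5,6,7,8-octahydroazulene-1-carboxylate | O[C@@H]1CCCC(C)(C)C2=C1C(C)(C(=O)OC)CC2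
F5 | step 7 | methyl (8S)-8-[1-(2-nitrobenzenesulfonyl)hydrazinyl]-1,4,4-trimethyl-1,2,3,4,5,6,7,8-octahydroazulene-1-carboxylate | NN([C@H]1CCCC(C)(C)C2=C1C(C)(C(=O)OC)CC2)S(=O)(=O)c1ccccc1[N+](=O)[O-]
F6 | step 7 | methyl (8S)-8-diazenyl-1,4,4-trimethyl-1,2,3,4,5,6,7,8-octahydroazulene-1-carboxylate | N=N[C@H]1CCCC(C)(C)C2=C1C(C)(C(=O)OC)CC2
F7 | step 7 | methyl (3aS)-1,4,4-trimethyl-1,2,3,3a,4,5,6,7-octahydroazulene-1-carboxylate | COC(=O)C1(C)CC[C@@H]2C1=CCCCC2(C)C
F8 | step 15 | (4R,5S)-5-{[(1S,2R,5S)-5-methyl-2-(propan-2-yl)cyclohexyl]oxy}-4-[(1R,3aR,8aS)-1,4,4-trimethyl-8-methylidenedecahydroazulen-1-yl]oxolan-2-one | C=C1CCCC(C)(C)[C@@H]2CC[C@@](C)([C@@H]3[C@@H](O[C@H]4C[C@@H](C)CC[C@@H]4C(C)C)OC(=O)C3)[C@H]12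
F9 | step 15 | tert-butyl 2-hydroxy-2-[(4R,5S)-5-(menthyloxy)-2-oxo-4-(hydroazulenyl)oxolan-3-yl]acetate | C=C1CCCC(C)(C)[C@@H]2CC[C@@](C)([C@@H]3[C@@H](O[C@H]4C[C@@H](C)CC[C@@H]4C(C)C)OC(=O)C3C(O)C(=O)OC(C)(C)C)[C@H]12
F10 | step 15 | tert-butyl 2-[(4S,5S)-5-(menthyloxy)-2-oxo-4-(hydroazulenyl)oxolan-3-ylidene]acetate | C=C1CCCC(C)(C)[C@@H]2CC[C@@](C)([C@@H]3[C@@H](O[C@H]4C[C@@H](C)CC[C@@H]4C(C)C)OC(=O)C3=CC(=O)OC(C)(C)C)[C@H]12
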